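## Analysis of the target

The target is a spiro acylphloroglucinol-type triketone. Ring A is an enolised 2-acylcyclohexane-1,3,5-trione, numbered here C1 (the carbon carrying both prenyl groups), C2 (ketone), C3 (spiro carbon), C4 (ketone), C5 (the carbon carrying the 3-methylbutanoyl group) and C6 (enol carbon). C3 also belongs to ring B (C3, C7, C8, C9, C10, C11), a cyclohexane trans-fused along C8–C9 to the cyclopentane ring C (C8, C14, C13, C12, C9); C10 and C14 are methyl carbinols. There are five stereocentres, 3S, 8S, 9R, 10S and 14R in this numbering. Ring B is a chair with C8–H and C9–H trans-diaxial, the C10 hydroxyl is axial on the face of C8–H, the C14 methyl is cis and the C14 hydroxyl trans to C8–H, and C3 is stereogenic only because its two carbonyl branches differ, C4 standing axial on the same face as the C10 hydroxyl. The sensitive groups are the acidic, metal-chelating β-triketone (prone to O-alkylation), two tertiary alcohols that dehydrate under strong acid, and two prenyl alkenes that tolerate neither ozone nor acid next to the enol. The difficulty is to relay configuration to the quaternary carbon C3, whose two substituents differ only at a distance, and to build a fully substituted ring A on that neopentyl centre beside four other stereocentres. The strategy rests on one observation: with C3 taken back to a malonate carbon and C10 to a ketone, ring B is an achiral cyclohexenone (C10 carbonyl, C9 α, C8 β). An enantioselective conjugate addition at C8 followed by alkylation at C9 then creates ring C and both ring-fusion centres, and the later C10 carbinol tells the two carboxyl groups on C3 apart by lactonisation.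

## Retrosynthetic reasoning

**C1–prenyl bonds.** Target 26 is cut at both C1–CH2 bonds to the spiro acyl trione 24 and two molecules of prenyl bromide 25. The prenyl groups come last because they would survive neither the two ozonolyses nor the acid stage used earlier. In 24, C1 is the only remaining doubly activated methylene, so the forward reaction is two successive C-alkylations of the trione dianion.

**Ring A (C1–C2 and C4–C5).** Ring A of 24 is opened at the two acyl–carbon bonds, leading to the lactone acid chloride 19 and 6-methylheptane-2,4-dione 20, used as its dianion 21. The cut is made here because the two carbonyl groups on C3 are chemically different in 19: the terminal carbanion of 21 goes to the acid chloride (C2), and the central carbon then closes on the lactone carbonyl (C4) through triketone 22. This transfers the C10 configuration to C3, brings in the acyl side chain with the ring, and frees the C10 hydroxyl.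

**Adjusting the C2 carboxyl.** Acid chloride 19 comes from acid 18, which comes from methyl ester 17 by nucleophilic demethylation at the methyl carbon, so the lactone acyl group is not touched. The silyl ether in 17 keeps the C14 hydroxyl of 16 out of the acid chloride chemistry.

**C14–CH3.** Carbinol 16 is traced to ketone 15 and a methyl organometallic, and 15 to the exocyclic alkene of 14 by ozonolysis. The methylene group is a ketone equivalent that is inert to everything before it. The lactone bridge of 14 and 15 locks ring B, so C8, now α to a ketone, cannot epimerise.

**C10–CH3 and the lactone C–O bond.** Lactone 14 is opened to hydroxy diester 13 and then to ketone 12. The forward reaction needs an equatorial methyl addition at C10, so that the new alkoxide is axial and can reach only the axial ester on C3.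

**Key disconnection (C8–C14 and C9–C12).** Ring C of 12 is cut at both bonds to the achiral enone 6 and the bifunctional boronate 9. These two bonds are chosen because they turn a bicyclic ketone with two stereocentres into a flat, symmetric precursor. The forward step needs a catalyst-controlled conjugate addition at C8, giving 10, then an enolate alkylation at C9 that first gives cis-fused 11 and, after equilibration, 12.

**Enone 6.** The C8=C9 bond comes from an intramolecular aldol condensation of keto aldehyde 4 through aldol 5. The aldehyde comes from the allyl group of 3, and 3 from alkylation of allylmalonate 1 with chloroacetone 2. Each step is standard, so the risk of the route stays in the key step.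

**Boronate 9.** The C–B bond is traced to the C–Br bond of 8, and the chloride of 8 to the alcohol of the commercial bromo alcohol 7. Deriving the boron position from a bromide, rather than from the regiochemistry of an alkyne hydrometalation, makes the substitution pattern of 9 unambiguous.

## Alternatives that were turned down

**Alternative 1:** Ring A is disconnected at C1–C2 and C4–C5 and this closure is made the organising step. Forward, the dianion 21 of 20 (LiN(iPr)2) is acylated at its terminal carbon by a lactone acid chloride of the type of 19, and its central carbon then attacks the lactone carbonyl to give the spiro acyl trione A1 (the same structure as 24), one diprenylation short of the target. For it: the step is convergent, sets C3 by relay from C10, frees the C10 hydroxyl and ends close to the target. Against it: it creates none of the stereocentres on rings B and C, leaves open how the lactone with C8, C9, C10 and C14 is obtained, and puts its polyanion chemistry on the most advanced intermediate. On ring A it is as strong as the chosen route, which uses the same closure as step 13. The chosen strategy adds a catalytic, enantioselective entry to the lactone that this closure needs.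

**Alternative 2:** Ring B and the lactone are disconnected together at C3–C11 and O–C10, leading to the cyclopentyl malonate A2, which carries an isopropenyl group on C9. Forward, Mn(OAc)3 (trivalent manganese) oxidises the C3–H malonate to its radical, which adds 6-endo to the isopropenyl CH2; the tertiary C10 radical is oxidised to the cation and captured by an ester carbonyl, giving lactone ester A3 (the same structure as 16). For it: one step forms ring B, the C10 centre and the lactone, and the cis relation of O–C10 and C4 is enforced by the bridge, not by reagent approach; on this point it is stronger than the chosen route, which needs two steps and a facial selectivity. Against it: A2 already holds three contiguous stereocentres (C8, C9, C14) that must be made enantiopure beforehand; 5-exo closure competes; capture by a methyl ester needs loss of the methyl group and competes with elimination at C10; and the oxidant is stoichiometric and acidic with a tertiary alcohol present. The chosen route reaches the same intermediate 16 from achiral materials with C8 set by a catalyst, so the alternative's saving is offset by the synthesis of A2.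

**Alternative 3:** Ring B is disconnected at C9–C10 and C7–C8 to the cyclobutanone diester A4 and the chiral-pool cyclopentenol A5. Forward, Ni(cod)2 with PCy3 (zerovalent nickel) couples the carbonyl carbon C10 with alkene carbon C9, cleaves C10–C7 by β-carbon elimination and forms C7–C8 by reductive elimination; base epimerisation at C9 would give hydrindanone A6. For it: it would be the shortest entry by far, takes its absolute configuration and the C14 carbinol from the chiral pool, and removes the late facial question at C14; on step economy and on C14 it is stronger than the chosen route. Against it: intermolecular insertion of an unactivated 1,2-disubstituted cycloalkene into a cyclobutanone has no close precedent, nothing controls which alkene carbon bonds to C10, the face is differentiated only by methyl against hydroxyl on C14, and the allylic oxygen invites β-oxygen elimination at nickel. The chosen strategy places the comparable ring construction on a precedented asymmetric reaction and accepts more steps for that.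

Key step: step 6

Remark: the acyl trione of ring A is written as its C6 enol; its enol tautomers interconvert and are treated as one compound.

## Route

Step 1
Reactants: 1 dimethyl 2-allylmalonate; 2 chloroacetone
Product: 3 dimethyl 2-allyl-2-(2-oxopropyl)malonate
Conditions: NaH, NaI (cat.), THF, 0 → 25 °C
Reagents that add atoms: none
Why: Malonate alkylation: the sodium enolate of 1 displaces chloride from 2 (SN2 at an α-halo ketone, iodide catalysis) and creates the quaternary carbon that becomes C3.

Step 2
Reactants: 3 dimethyl 2-allyl-2-(2-oxopropyl)malonate
Product: 4 dimethyl 2-(2-oxoethyl)-2-(2-oxopropyl)malonate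
Conditions: O3, CH2Cl2/MeOH, −78 °C; then Me2S, −78 → 25 °C
Reagents that add atoms: ozone, [O-][O+]=O
Why: Ozonolysis of the terminal alkene with reductive work-up gives the aldehyde (C8); ketone and esters are inert to ozone.

Step 3
Reactants: 4 dimethyl 2-(2-oxoethyl)-2-(2-oxopropyl)malonate
Product: 6 dimethyl 5-oxocyclohex-3-ene-1,1-dicarboxylate, via aldol 5 (not isolated)
Conditions: piperidine, AcOH, toluene, 80 °C
Reagents that add atoms: none
Why: Intramolecular aldol condensation: only the methyl ketone carbon can reach the aldehyde in a six-membered ring (the other enolisable positions would give four-membered rings), and dehydration of 5 gives the conjugated enone.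

Step 4
Reactants: 7 3-bromobut-3-en-1-ol
Product: 8 2-bromo-4-chlorobut-1-ene
Conditions: PPh3, CCl4, CH2Cl2, 40 °C
Reagents that add atoms: carbon tetrachloride, ClC(Cl)(Cl)Cl
Why: Appel reaction of a primary alcohol; the vinyl bromide is inert to the phosphonium intermediates.

Step 5
Reactants: 8 2-bromo-4-chlorobut-1-ene
Product: 9 2-(4-chlorobut-1-en-2-yl)-4,4,5,5-tetramethyl-1,3,2-dioxaborolane
Conditions: B2pin2, PdCl2(PPh3)2 (3 mol %), PPh3, KOPh, toluene, 50 °C
Reagents that add atoms: bis(pinacolato)diboron, CC1(C)OB(OC1(C)C)B1OC(C)(C)C(C)(C)O1
Why: Miyaura borylation of an alkenyl bromide; oxidative addition takes place at the sp2 C–Br bond only, so the primary alkyl chloride is retained and boron sits at the internal alkene carbon.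

Step 6
Reactants: 6 dimethyl 5-oxocyclohex-3-ene-1,1-dicarboxylate; 9 2-(4-chlorobut-1-en-2-yl)-4,4,5,5-tetramethyl-1,3,2-dioxaborolane
Product: 12 dimethyl (3aS,7aR)-3-methylidene-7-oxooctahydro-5H-indene-5,5-dicarboxylate (trans-fused), via chloro ketone 10 (not isolated), via cis-fused ketone 11 (not isolated)
Conditions: Rh(acac)(C2H4)2 (3 mol %), (S)-BINAP, dioxane/H2O 10:1, 100 °C; extractive work-up; then KOtBu, THF/t-BuOH, 0 → 25 °C
Reagents that add atoms: none
Why: Transmetallation of 9 to a hydroxo-rhodium–(S)-BINAP species gives an alkenylrhodium intermediate (monovalent rhodium) that inserts the C8=C9 bond of 6; water cleaves the oxa-π-allyl rhodium, releases ketone 10 and regenerates the hydroxo complex. The closest known reaction type is the Hayashi–Miyaura asymmetric 1,4-addition of alkenylboron reagents to cyclohexenones, joined here to a methylenecyclopentane annulation by enolate cycloalkylation. C8 is set by the ligand alone because 6 is achiral: (S)-BINAP is expected to give (3S)-10 by the facial sense established for 2-cyclohexenone, and the other antipode of the ligand is available should the sense differ. With KOtBu both enolates of the C10 ketone form reversibly, but only the C9 enolate can reach C12 in a five-membered transition state, so ring C closes by 5-exo-tet displacement of chloride (C9–C12); the C11 enolate would need a bridged seven-membered ring. The kinetic cis-fused ketone 11 epimerises at C9 through the same enolate, and the trans-fused 12 should prevail because the cis isomer must place C12 axial, its other chair putting C14 syn-axial to an ester on C3. The step needs C- over O-alkylation and substitution over loss of HCl: the five-membered carbocyclic closure is favoured over a seven-membered enol ether, and the intramolecular alkylation should outrun E2 at the unactivated primary chloride. The hindered alkoxide leaves the methyl esters alone, and C8 is not acidic, so the enantiomeric purity from the rhodium stage is kept.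

Step 7
Reactants: 12 dimethyl (3aS,7aR)-3-methylidene-7-oxooctahydro-5H-indene-5,5-dicarboxylate
Product: 14 bridged γ-lactone methyl ester with the C14 exocyclic methylene (C10–O closed onto the axial C3 carboxyl; rings B and C trans-fused), via hydroxy diester 13 (not isolated)
Conditions: MeLi, CeCl3, THF, −78 °C; NH4Cl (aq); then DBU (cat.), toluene, 60 °C
Reagents that add atoms: methyllithium, [Li]C
Why: Organocerium 1,2-addition is non-basic and ketone-selective, so the esters and the α-hydrogens are left alone. The reagent enters equatorially, away from the axial ester on C3 and the axial C8–H, so the C10 hydroxyl of 13 is axial and cis to that ester. Base-catalysed lactonisation can then involve only the axial ester, which fixes C3 (lactone carbonyl = C4, free ester = C2).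

Step 8
Reactants: 14 bridged γ-lactone methyl ester with the C14 exocyclic methylene
Product: 15 bridged γ-lactone methyl ester with the C14 ketone
Conditions: O3, CH2Cl2/MeOH, −78 °C; then Me2S, −78 → 25 °C
Reagents that add atoms: ozone, [O-][O+]=O
Why: Ozonolysis of the 1,1-disubstituted alkene; the lactone and ester are inert. C8, now α to the ketone, keeps its configuration because its epimer would put C14 syn-axial to the lactone bridge on the locked chair.

Step 9
Reactants: 15 bridged γ-lactone methyl ester with the C14 ketone
Product: 16 bridged γ-lactone methyl ester with the C14 methyl carbinol (methyl cis and hydroxyl trans to C8–H)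
Conditions: MeLi, CeCl3, THF, −78 °C
Reagents that add atoms: methyllithium, [Li]C
Why: Organocerium addition avoids enolisation at C8 and C13 and spares lactone and ester at −78 °C. The bulky reagent should approach C14 from the face of C8–H, anti to C7 and away from the syn-axial hydrogens on C9 and C7, as methyl organometallics do with 2-alkylcyclopentanones, which places the methyl cis to C8–H.

Step 10
Reactants: 16 bridged γ-lactone methyl ester with the C14 methyl carbinol
Product: 17 C14 triethylsilyl ether of 16
Conditions: TESOTf, 2,6-lutidine, CH2Cl2, 0 °C; NaHCO3 (aq)
Reagents that add atoms: triethylsilyl trifluoromethanesulfonate, CC[Si](CC)(CC)OS(=O)(=O)C(F)(F)F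
Why: Silylation of a tertiary alcohol with a silyl triflate and a hindered base; the ether keeps the C14 hydroxyl out of the acid chloride and dianion steps.

Step 11
Reactants: 17 C14 triethylsilyl ether of 16
Product: 18 lactone carboxylic acid (C2 acid; C14 triethylsilyl ether)
Conditions: LiI, pyridine, 115 °C; then cold 0.5 M HCl
Reagents that add atoms: none
Why: SN2 demethylation by iodide at the methyl carbon is indifferent to the neopentyl position of the ester, and the lactone cannot react this way because its alkyl carbon (C10) is tertiary. Decarboxylation of the carboxylate is blocked, since it would require a bridgehead lactone enolate (Bredt's rule).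

Step 12
Reactants: 18 lactone carboxylic acid
Product: 19 lactone acid chloride (C2 acid chloride; C14 triethylsilyl ether)
Conditions: 1-chloro-N,N,2-trimethylprop-1-en-1-amine, CH2Cl2, 0 → 25 °C; concentrated and used crude
Reagents that add atoms: 1-chloro-N,N,2-trimethylprop-1-en-1-amine, CC(C)=C(Cl)N(C)C
Why: The α-chloroenamine converts the acid into its chloride under neutral conditions, without HCl, so the silyl ether and the lactone persist; the acid has no α-hydrogen, so no ketene can form.

Step 13
Reactants: 19 lactone acid chloride; 20 6-methylheptane-2,4-dione
Product: 24 spiro acyl trione diol (the target lacking both prenyl groups), via dilithium dianion 21 (not isolated), via triketone lactone 22 (not isolated), via silyl ether 23 (not isolated)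
Conditions: 20 (3 equiv), LiN(iPr)2 (6 equiv), THF, −78 → 0 °C; then 19, −78 → 25 °C; then 2 M HCl, THF, 25 °C
Reagents that add atoms: none
Why: β-Diketone dianions react at the terminal (methyl-derived) carbon, and the acid chloride is far more electrophilic than the lactone, so C1–C2 forms first (22). The central carbon C5 of the resulting diketonate then closes on the lactone carbonyl C4 in a Dieckmann-type Claisen condensation, the only six-membered C–C closure available, driven by the stabilised trione anion and by loss of the bridged-ring strain. Because C2 came from the free carboxyl and C4 from the lactone, C3 has the required configuration; the acid stage removes the silyl ether before any prenyl group is present.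

Step 14
Reactants: 24 spiro acyl trione diol; 25 prenyl bromide (2.5 equiv)
Product: 26 CNP0198642.2 (3S,8S,9R,10S,14R in the numbering used here)
Conditions: NaOMe, MeOH, 0 → 25 °C
Reagents that add atoms: none
Why: Double C-alkylation of the acyl trione dianion at C1, the only ring carbon still bearing hydrogen between two carbonyls, as in the gem-diprenylation of acylphloroglucinols; the protic medium favours C- over O-alkylation, and the tertiary alcohols do not react.

## Compound list

1 | dimethyl 2-allylmalonate | COC(=O)C(CC=C)C(=O)OC | starting material
2 | chloroacetone | CC(=O)CCl | starting material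
3 | dimethyl 2-allyl-2-(2-oxopropyl)malonate | COC(=O)C(CC=C)(CC(C)=O)C(=O)OC | intermediate
4 | dimethyl 2-(2-oxoethyl)-2-(2-oxopropyl)malonate | COC(=O)C(CC=O)(CC(C)=O)C(=O)OC | intermediate
5 | dimethyl 3-hydroxy-5-oxocyclohexane-1,1-dicarboxylate (racemic aldol) | COC(=O)C1(C(=O)OC)CC(O)CC(=O)C1 | intermediate
6 | dimethyl 5-oxocyclohex-3-ene-1,1-dicarboxylate | COC(=O)C1(C(=O)OC)CC=CC(=O)C1 | intermediate
7 | 3-bromobut-3-en-1-ol | OCCC(Br)=C | starting material
8 | 2-bromo-4-chlorobut-1-ene | ClCCC(Br)=C | intermediate
9 | 2-(4-chlorobut-1-en-2-yl)-4,4,5,5-tetramethyl-1,3,2-dioxaborolane | ClCCC(=C)B1OC(C)(C)C(C)(C)O1 | intermediate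
10 | dimethyl (3S)-3-(4-chlorobut-1-en-2-yl)-5-oxocyclohexane-1,1-dicarboxylate | COC(=O)C1(C(=O)OC)C[C@H](C(=C)CCCl)CC(=O)C1 | intermediate
11 | dimethyl (3aS,7aS)-3-methylidene-7-oxooctahydro-5H-indene-5,5-dicarboxylate (cis-fused) | COC(=O)C1(C(=O)OC)C[C@H]2[C@H](CCC2=C)C(=O)C1 | intermediate
12 | dimethyl (3aS,7aR)-3-methylidene-7-oxooctahydro-5H-indene-5,5-dicarboxylate (trans-fused) | COC(=O)C1(C(=O)OC)C[C@H]2[C@@H](CCC2=C)C(=O)C1 | intermediate
13 | dimethyl (3aS,7S,7aR)-7-hydroxy-7-methyl-3-methylideneoctahydro-5H-indene-5,5-dicarboxylate | COC(=O)C1(C(=O)OC)C[C@H]2[C@@H](CCC2=C)[C@@](C)(O)C1 | intermediate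
14 | bridged γ-lactone methyl ester, C14 exocyclic methylene (C10–O on C4; trans-fused; bridge on the face of C8–H) | COC(=O)[C@@]12C[C@H]3[C@@H](CCC3=C)[C@@](C)(OC1=O)C2 | intermediate
15 | bridged γ-lactone methyl ester, C14 ketone | COC(=O)[C@@]12C[C@H]3[C@@H](CCC3=O)[C@@](C)(OC1=O)C2 | intermediate
16 | bridged γ-lactone methyl ester, C14 methyl carbinol (methyl cis to C8–H) | COC(=O)[C@@]12C[C@H]3[C@@H](CC[C@@]3(C)O)[C@@](C)(OC1=O)C2 | intermediate
17 | C14 triethylsilyl ether of 16 | COC(=O)[C@@]12C[C@H]3[C@@H](CC[C@@]3(C)O[Si](CC)(CC)CC)[C@@](C)(OC1=O)C2 | intermediate
18 | lactone carboxylic acid (C14 triethylsilyl ether) | OC(=O)[C@@]12C[C@H]3[C@@H](CC[C@@]3(C)O[Si](CC)(CC)CC)[C@@](C)(OC1=O)C2 | intermediate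
19 | lactone acid chloride (C14 triethylsilyl ether) | ClC(=O)[C@@]12C[C@H]3[C@@H](CC[C@@]3(C)O[Si](CC)(CC)CC)[C@@](C)(OC1=O)C2 | intermediate
20 | 6-methylheptane-2,4-dione | CC(=O)CC(=O)CC(C)C | starting material
21 | dilithium dianion of 20 (terminal dienolate) | [Li+].[Li+].C=C([O-])C=C([O-])CC(C)C | intermediate
22 | triketone lactone (C1–C2 formed; C14 triethylsilyl ether) | CC(C)CC(=O)CC(=O)CC(=O)[C@@]12C[C@H]3[C@@H](CC[C@@]3(C)O[Si](CC)(CC)CC)[C@@](C)(OC1=O)C2 | intermediate
23 | spiro acyl trione, C14 triethylsilyl ether, C10 hydroxyl free | CC(C)CC(=O)C1=C(O)CC(=O)[C@@]2(C[C@H]3[C@@H](CC[C@@]3(C)O[Si](CC)(CC)CC)[C@@](C)(O)C2)C1=O | intermediate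
24 | spiro acyl trione diol (C1 unsubstituted) | CC(C)CC(=O)C1=C(O)CC(=O)[C@@]2(C[C@H]3[C@@H](CC[C@@]3(C)O)[C@@](C)(O)C2)C1=O | intermediate
25 | prenyl bromide (1-bromo-3-methylbut-2-ene) | CC(C)=CCBr | starting material
26 | CNP0198642.2 | CC(C)=CCC1(CC=C(C)C)C(=O)[C@@]2(C[C@H]3[C@@H](CC[C@@]3(C)O)[C@@](C)(O)C2)C(=O)C(C(=O)CC(C)C)=C1O | target

## Step count and least certain steps

Total: 14 steps. Longest linear sequence: 12 steps (1 → 26 through steps 1–3 and 6–14); the boronate branch (steps 4 and 5) joins at step 6.

**Step 6 (key step).** The 1,1-disubstituted alkenyl group may transmetallate and insert slowly, so that protodeboronation or hydrolysis of the C–Cl bond in hot aqueous dioxane outruns the addition and the enantioselectivity erodes. In the base stage, loss of HCl to a diene or incomplete equilibration at C9 would leave cis-fused material, which would have to be separated and resubmitted to base. The boronic acid can replace the pinacol ester without changing the plan. Fallback: from 6, the C8–C14 bond is made without water and without boron. NiCl2(dppp)-catalysed α-hydroalumination of commercial 4-chlorobut-1-yne with iBu2AlH gives (4-chlorobut-1-en-2-yl)bis(2-methylpropyl)aluminium F1, which is added to 6 under Cu(OTf)2 and a chiral phosphoramidite ligand in Et2O at −30 °C. Acidic work-up rejoins the route at 10, which is closed to 12 with KOtBu as before.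

**Step 9.** Facial discrimination at the C14 carbonyl is the least secure stereochemical call of the route: torsional preference for attack anti to C8–H opposes the steric preference assumed here, and attack on that face would give the C14 epimer. Fallback: from 14, steps 8 and 9 are left out and the C14–O bond is formed instead of the C14–CH3 bond. Co(acac)2, PhSiH3 and O2 in THF/iPrOH (Mukaiyama hydration) generate the tertiary C14 radical, which O2 traps; the C14 hydroperoxide F2 that accompanies the alcohol is reduced with PPh3, and the route is rejoined at 16. If the ring favours approach anti to C8–H, this gives the required configuration, so the two methods complement each other.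

**Step 13.** The acid chloride may acylate the dianion on oxygen or twice, and the polyanion of 22 may be too unreactive to close on the lactone or may close through oxygen. Fallback: from 20 and 19, the acylation is done without base. Dione 20 is converted (Me3SiCl/Et3N, then LiN(iPr)2/Me3SiCl) into 6-methyl-2,4-bis(trimethylsilyloxy)hepta-1,3-diene F3, which is acylated at its terminal carbon by 19 in CH2Cl2 (−78 → 20 °C). Mild hydrolysis gives 22, now isolated, and a separate Dieckmann-type closure with a non-nucleophilic base (DBU or 2 equiv KOtBu in THF) leads through 23 and the acid stage back to 24.

**Step 14.** O-Prenylation of the trione enolates and a stalled second alkylation at the hindered C1 are the likely losses. Fallback: from 24, double Tsuji–Trost allylation with allyl methyl carbonate and Pd(PPh3)4 (zerovalent palladium) in THF, which alkylates the soft carbon C1 selectively, gives the gem-diallyl trione F4. Cross-metathesis of both allyl groups with 2-methylbut-2-ene under the second-generation Grubbs catalyst RuCl2(=CHPh)(PCy3)(H2IMes) then gives 26.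

## Further compounds

F1 | step 6 | (4-chlorobut-1-en-2-yl)bis(2-methylpropyl)aluminium | ClCCC(=C)[Al](CC(C)C)CC(C)C
F2 | step 9 | C14 hydroperoxide of the bridged γ-lactone methyl ester | COC(=O)[C@@]12C[C@H]3[C@@H](CC[C@@]3(C)OO)[C@@](C)(OC1=O)C2
F3 | step 13 | 6-methyl-2,4-bis(trimethylsilyloxy)hepta-1,3-diene | C=C(O[Si](C)(C)C)C=C(O[Si](C)(C)C)CC(C)C
F4 | step 14 | gem-diallyl analogue of 26 | C=CCC1(CC=C)C(=O)[C@@]2(C[C@H]3[C@@H](CC[C@@]3(C)O)[C@@](C)(O)C2)C(=O)C(C(=O)CC(C)C)=C1O
A1 | alternative 1 | spiro acyl trione with C1 unsubstituted (same structure as 24) | CC(C)CC(=O)C1=C(O)CC(=O)[C@@]2(C[C@H]3[C@@H](CC[C@@]3(C)O)[C@@](C)(O)C2)C1=O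
A2 | alternative 2 | dimethyl 2-[(2-hydroxy-2-methyl-5-isopropenylcyclopentyl)methyl]malonate (C8, C9, C14 as in the target) | COC(=O)C(C[C@H]1[C@@H](CC[C@@]1(C)O)C(C)=C)C(=O)OC
A3 | alternative 2 | bridged γ-lactone methyl ester with the C14 carbinol (same structure as 16) | COC(=O)[C@@]12C[C@H]3[C@@H](CC[C@@]3(C)O)[C@@](C)(OC1=O)C2
A4 | alternative 3 | diisopropyl 3-oxocyclobutane-1,1-dicarboxylate | CC(C)OC(=O)C1(C(=O)OC(C)C)CC(=O)C1
A5 | alternative 3 | (R)-1-methylcyclopent-2-en-1-ol | C[C@]1(O)C=CCC1
A6 | alternative 3 | trans-fused hydrindanone gem-diisopropyl ester with the C14 carbinol | CC(C)OC(=O)C1(C(=O)OC(C)C)C[C@H]2[C@@H](CC[C@@]2(C)O)C(=O)C1
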